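Larch and birch, the two runs you have, show how fast the starting material goes and how late the target appears, and from those two things you can reckon gamma and delta in advance.

| setting | larch | birch | gamma | delta |
|---|---|---|---|---|
| starting material | 20 mM | 20 mM | 20 mM | 20 mM |
| coupling partner | 24 mM | 24 mM | 24.0 mM | 24.0 mM |
| protic impurity | 5 mM | 20 mM | 10.0 mM | 10.0 mM |
| temperature | 35 °C | 46 °C | 50 °C | 30 °C |
| remark | run made earlier | run made earlier |  |  |
| time |  |  | 5.0 min | 5.0 min |

| run | time / min | target / % | starting material / % |
|---|---|---|---|
| larch | 0.833 | 0.2 | 93.1 |
| larch | 3.00 | 1.8 | 80.6 |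
| larch | 5.00 | 5.2 | 71.8 |
| larch | 8.00 | 9.3 | 60.8 |
| larch | 10.0 | 12.7 | 54.9 |
| birch | 0.417 | 0.6 | 82.1 |
| birch | 1.33 | 1.2 | 55.2 |
| birch | 2.50 | 5.5 | 35.9 |
| birch | 4.00 | 6.9 | 23.0 |
| birch | 5.00 | 10.2 | 18.0 |

(standard deviation of a reading: 0.5 percentage points)

- the flask that comes out highest in amount of target, in percent of the starting material charged, or "all alike" when all lie within 1.5 percentage points (gamma / delta / all alike)
- target at the end, in percent of the starting material charged, gamma
- target at the end, in percent of the starting material charged, delta

Take the main step first and treat the loss as pseudo-first-order, with c(starting material) falling as exp(−kt). The last readings give k = 0.0600 min⁻¹ in larch and 0.343 min⁻¹ in birch, a factor of 5.72 for a hotter flask with 4.00 times the impurity. Gamma and delta hold 10.0 mM of protic impurity, the geometric middle of the two runs, and each stands about one temperature gap from the middle of 35 °C and 46 °C. So my own reckoning starts from 0.143 min⁻¹ and, guessing that the impurity takes a square-root share of the factor, multiplies or divides by 2.86, which gives 0.410 min⁻¹ for gamma and 0.0501 min⁻¹ for delta. If lost material were target at once, gamma would read 87.1% and delta 22.2%.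

Now add the lag: at its first reading larch has lost 6.90% but shows 0.2% of target. Let target form in proportion to the material that has left the starting material, and integrate while target is small: target equals a constant times the hold-up time H, which is t minus the lost fraction divided by k. Larch gives H = 2.48 min and a constant of 0.0512 min⁻¹, birch 2.61 min and 0.0391 min⁻¹. I carry their mean as the capture constant, the fraction of held material turned into target per minute, 0.0452 min⁻¹. With H of 2.88 min for gamma and 0.578 min for delta, the numbers shrink to 13.0% and 2.61%.

The rest, whatever leaves the starting material and never becomes target, sits inside the constant, which reads lower in birch than in larch; with birch's constant my estimate for gamma is 11.3%, and with larch's it is 14.7%.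

The forecast names gamma, with 20% for gamma and 1.2% for delta, and reads the same lag: “Target lags behind starting-material loss, which points to an intermediate that slowly turns into target.” My gamma is lower and my delta higher.

Gamma ends at 16.1% and delta at 2.58%, so gamma stands highest, as forecast.

    starting material + coupling partner ⇌ intermediate A (K = 1000 M⁻¹, k = 0.0760 M⁻¹ s⁻¹, Ea = 73.0 kJ mol⁻¹, ΔH = −44.0 kJ mol⁻¹)
    starting material → intermediate B (k = 0.00130 s⁻¹, Ea = 105 kJ mol⁻¹)
    intermediate B → side product (k = 0.00780 s⁻¹, Ea = 100 kJ mol⁻¹)
    coupling partner + intermediate A → target (k = 0.420 M⁻¹ s⁻¹, Ea = 49.0 kJ mol⁻¹)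
    starting material + protic impurity → quenched substrate (k = 0.450 M⁻¹ s⁻¹, Ea = 67.0 kJ mol⁻¹)
    (constants at 50 °C)

Put back into the capture constant, these ends read 0.0672 min⁻¹ for gamma and 0.0352 min⁻¹ for delta. The flask like delta with 96 mM of coupling partner reaches 19.8% and reads 0.162 min⁻¹, which is 4.60 times delta's for 4.00 times the partner. At the start of delta, starting material goes to quenched substrate 2.9 times as fast as to intermediate A, counting the forward step alone. After 5.00 min, delta holds 17.8% of quenched substrate against 2.58% of target.

The numbers in the tables are calculated for substances that don't exist.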